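**Retrosynthetic overview**
- The target is 3,5,7,3',5'-pentahydroxy-8,4'-dimethoxyflavone. The four phenol-protecting benzyl groups are removed last, and the C3 hydroxyl is put onto a finished flavone by C3 lithiation, borylation and oxidation.
- Ring C is cut at O1–C2, C3–C4 and C4–C4a. This leads back to an ortho-iodophenol (ring A), carbon monoxide (C4) and a terminal aryl alkyne (ring B, C2, C3), joined in one palladium operation.
- The strategy rests on ring A being a 2-methoxyphloroglucinol whose C8 methoxy carbon lies between C8a–O1 and C7–OH. With the C5 oxygen benzylated, the arene has a mirror plane through C–OMe and C–OBn, so one iodination gives one iodide, and only the hydroxyl ortho to iodine can become O1. The chromone must therefore be 8-methoxy, never 6-methoxy.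
- The ring A piece comes from 2-methoxyresorcinol by borylation and oxidation of its single unhindered C–H. The ring B alkyne comes from methyl 3,5-dihydroxy-4-methoxybenzoate via the aldehyde.
- Ring order: rings A and B are purchased benzene rings that are only decorated. Ring C is the only ring built, in the step that also joins the two halves.

Key step: step 11

Assumption: the transient enaminone 15 is drawn as its E isomer, although either geometry would close to the same chromone.

**Route**

Step 1
Reactants: 1 2-methoxybenzene-1,3-diol (2-methoxyresorcinol)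
Product: 2 2-methoxy-1,3-bis(methoxymethoxy)benzene
Conditions: NaH, MOMCl, DMF, 0 °C to rt
Reagents that add atoms: chloromethyl methyl ether (MOMCl), COCCl
Why: Double Williamson-type O-alkylation of the bis-phenoxide with MOMCl should be clean, and the MOM acetals tolerate the later borylation, basic peroxide and benzylation yet leave under mild acid that spares a benzyl ether.

Step 2
Reactants: 2 2-methoxy-1,3-bis(methoxymethoxy)benzene
Product: 3 2-[4-methoxy-3,5-bis(methoxymethoxy)phenyl]-4,4,5,5-tetramethyl-1,3,2-dioxaborolane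
Conditions: B2pin2, [Ir(OMe)(cod)]2 (1.5 mol%), 4,4'-di-tert-butyl-2,2'-bipyridine (3 mol%), THF, 80 °C
Reagents that add atoms: bis(pinacolato)diboron, CC1(C)OB(OC1(C)C)B1OC(C)(C)C(C)(C)O1
Why: Iridium-catalysed aromatic C–H borylation is governed by sterics, and in this 1,2,3-trisubstituted ring only C5–H has no ortho substituent, so the boron should enter meta to both MOM ethers and para to the methoxy group.

Step 3
Reactants: 3 2-[4-methoxy-3,5-bis(methoxymethoxy)phenyl]-4,4,5,5-tetramethyl-1,3,2-dioxaborolane
Product: 4 4-methoxy-3,5-bis(methoxymethoxy)phenol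
Conditions: 30% aq H2O2, NaOH, THF, 0 °C; then aq NH4Cl
Reagents that add atoms: hydrogen peroxide, OO
Why: Oxidation of the aryl boronate by hydroperoxide anion proceeds by 1,2-migration of the aryl group from boron to oxygen and hydrolysis of the borate, under basic conditions that the MOM acetals tolerate.

Step 4
Reactants: 4 4-methoxy-3,5-bis(methoxymethoxy)phenol
Product: 5 5-benzyloxy-2-methoxy-1,3-bis(methoxymethoxy)benzene
Conditions: BnBr, K2CO3, DMF, rt
Reagents that add atoms: benzyl bromide, BrCc1ccccc1
Why: Williamson etherification of the only free phenol with benzyl bromide installs the group that later keeps the C5 oxygen of the flavone out of the ring closure.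

Step 5
Reactants: 5 5-benzyloxy-2-methoxy-1,3-bis(methoxymethoxy)benzene
Product: 6 5-benzyloxy-2-methoxybenzene-1,3-diol
Conditions: HCl (1 M in MeOH), MeOH/THF, 40 °C
Reagents that add atoms: none
Why: Acid-catalysed acetal exchange with methanol removes both MOM groups while the benzyl and methyl aryl ethers are inert, which should give the mirror-symmetric diol.

Step 6
Reactants: 6 5-benzyloxy-2-methoxybenzene-1,3-diol
Product: 7 5-benzyloxy-4-iodo-2-methoxybenzene-1,3-diol
Conditions: NIS (1.0 equiv), MeCN, −30 to 0 °C, dark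
Reagents that add atoms: N-iodosuccinimide, O=C1CCC(=O)N1I
Why: Electrophilic aromatic iodination by NIS can only occur at C4 or C6, which are equivalent by the mirror plane through C2 and C5 and each activated by three oxygen donors, so one equivalent at low temperature should give a single mono-iodide with iodine between a free OH and the benzyl ether.

Step 7
Reactants: 8 methyl 3,5-dihydroxy-4-methoxybenzoate
Product: 9 methyl 3,5-bis(benzyloxy)-4-methoxybenzoate
Conditions: BnBr, K2CO3, DMF, 60 °C
Reagents that add atoms: benzyl bromide, BrCc1ccccc1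
Why: Double Williamson etherification of the two phenols flanking the methoxy group should proceed with the methyl ester untouched by K2CO3 in DMF.

Step 8
Reactants: 9 methyl 3,5-bis(benzyloxy)-4-methoxybenzoate
Product: 10 [3,5-bis(benzyloxy)-4-methoxyphenyl]methanol
Conditions: LiAlH4, THF, 0 °C
Reagents that add atoms: none
Why: Hydride reduction of the methyl ester by LiAlH4 gives the primary benzylic alcohol while aryl benzyl and methyl ethers are inert.

Step 9
Reactants: 10 [3,5-bis(benzyloxy)-4-methoxyphenyl]methanol
Product: 11 3,5-bis(benzyloxy)-4-methoxybenzaldehyde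
Conditions: MnO2, CH2Cl2, rt
Reagents that add atoms: none
Why: MnO2 oxidises benzylic alcohols selectively and stops at the aldehyde.

Step 10
Reactants: 11 3,5-bis(benzyloxy)-4-methoxybenzaldehyde
Product: 12 1,3-bis(benzyloxy)-5-ethynyl-2-methoxybenzene
Conditions: dimethyl (1-diazo-2-oxopropyl)phosphonate, K2CO3, MeOH/THF, rt
Reagents that add atoms: dimethyl (1-diazo-2-oxopropyl)phosphonate (Ohira–Bestmann reagent), CC(=O)C(=[N+]=[N-])P(=O)(OC)OC
Why: In this Ohira–Bestmann (Seyferth–Gilbert) homologation, methanolysis of the reagent gives the dimethyl diazomethylphosphonate anion, olefination of the aldehyde gives a diazoalkene, and loss of N2 with a 1,2-hydride shift gives the terminal alkyne under mild base that suits the electron-rich aldehyde.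

Step 11
Reactants: 7 5-benzyloxy-4-iodo-2-methoxybenzene-1,3-diol; 12 1,3-bis(benzyloxy)-5-ethynyl-2-methoxybenzene; 13 carbon monoxide
Product: 16 5-benzyloxy-7-hydroxy-8-methoxy-2-[3,5-bis(benzyloxy)-4-methoxyphenyl]-4H-chromen-4-one, via ortho-hydroxyaryl ynone 14 (not isolated), via beta-diethylamino enone 15 (not isolated)
Conditions: PdCl2(dppf) (5 mol%), CO (20 atm), Et2NH, 100 °C, no copper
Reagents that add atoms: carbon monoxide (compound 13), [C-]#[O+]
Why: Zerovalent palladium, formed from PdCl2(dppf) under amine and CO, inserts into the C–I bond of 7, CO migratory insertion gives the aroylpalladium iodide, and the amine-deprotonated alkyne 12 is transferred and reductively eliminated to give ynone 14, which forms C4a–C4 and C4–C3. Et2NH then adds to the ynone to give the beta-amino enone 15, and the neighbouring phenol attacks the beta carbon and expels the amine, which forms O1–C2 and closes ring C in a formal 6-endo addition–elimination mode instead of the 5-exo mode that leads to an aurone. The closest known reaction type is the palladium-catalysed carbonylative Sonogashira annulation of ortho-iodophenols with terminal aryl acetylenes to flavones. No stereocentre is created. The step needs CO insertion to outrun direct alkynylation, which would end in a 2-arylbenzofuran; this is secured by CO pressure, the absence of copper and an electron-rich aryl group that migrates readily to CO. It also needs the 8-methoxy regiochemistry, which the substrate secures because the iodine-bearing carbon lies between one free OH (on the carbon next to C–OMe) and the benzylated oxygen, so only that OH can become O1, the para OH (the future C7–OH) cannot reach the ynone, and the basic medium rules out an acid-induced Wessely–Moser shift of the methoxy group to C6.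

Step 12
Reactants: 16 5-benzyloxy-7-hydroxy-8-methoxy-2-[3,5-bis(benzyloxy)-4-methoxyphenyl]-4H-chromen-4-one
Product: 17 5,7-bis(benzyloxy)-8-methoxy-2-[3,5-bis(benzyloxy)-4-methoxyphenyl]-4H-chromen-4-one
Conditions: BnBr, K2CO3, DMF, rt
Reagents that add atoms: benzyl bromide, BrCc1ccccc1
Why: Williamson etherification of the only free phenol, the acidic C7–OH that is conjugated with the C4 carbonyl, protects it before strong base is used at C3.

Step 13
Reactants: 17 5,7-bis(benzyloxy)-8-methoxy-2-[3,5-bis(benzyloxy)-4-methoxyphenyl]-4H-chromen-4-one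
Product: 20 5,7-bis(benzyloxy)-3-hydroxy-8-methoxy-2-[3,5-bis(benzyloxy)-4-methoxyphenyl]-4H-chromen-4-one, via 3-lithioflavone 18 (not isolated), via flavon-3-yl dimethyl boronate 19 (not isolated)
Conditions: LiN(iPr)2, THF, −78 °C; B(OMe)3, −78 to 0 °C; AcOH, 30% aq H2O2, 0 °C to rt
Reagents that add atoms: hydrogen peroxide, OO
Why: C3–H, the only vinylic hydrogen of the pyranone and alpha to the carbonyl, is removed by LiN(iPr)2 at −78 °C, the 3-lithio species is trapped by B(OMe)3 and the C–B bond is oxidised in place by H2O2, a known lithiation–borylation–oxidation route from flavones to flavonols.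

Step 14
Reactants: 20 5,7-bis(benzyloxy)-3-hydroxy-8-methoxy-2-[3,5-bis(benzyloxy)-4-methoxyphenyl]-4H-chromen-4-one
Product: 21 2-(3,5-dihydroxy-4-methoxyphenyl)-3,5,7-trihydroxy-8-methoxy-4H-chromen-4-one (target CNP0103387.0)
Conditions: H2 (1 atm), 10% Pd/C, THF/MeOH, rt
Reagents that add atoms: none
Why: Catalytic hydrogenolysis cleaves the four benzylic C–O bonds over Pd/C while the aryl methyl ethers and the conjugated, hydrogen-bonded flavonol core resist reduction under one atmosphere of H2.

**Compound list**

1 | 2-methoxybenzene-1,3-diol (2-methoxyresorcinol) | COc1c(O)cccc1O | starting material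
2 | 2-methoxy-1,3-bis(methoxymethoxy)benzene | COCOc1cccc(OCOC)c1OC | intermediate
3 | 2-[4-methoxy-3,5-bis(methoxymethoxy)phenyl]-4,4,5,5-tetramethyl-1,3,2-dioxaborolane | COCOc1cc(B2OC(C)(C)C(C)(C)O2)cc(OCOC)c1OC | intermediate
4 | 4-methoxy-3,5-bis(methoxymethoxy)phenol | COCOc1cc(O)cc(OCOC)c1OC | intermediate
5 | 5-benzyloxy-2-methoxy-1,3-bis(methoxymethoxy)benzene | COCOc1cc(OCc2ccccc2)cc(OCOC)c1OC | intermediate
6 | 5-benzyloxy-2-methoxybenzene-1,3-diol | COc1c(O)cc(OCc2ccccc2)cc1O | intermediate
7 | 5-benzyloxy-4-iodo-2-methoxybenzene-1,3-diol | COc1c(O)cc(OCc2ccccc2)c(I)c1O | intermediate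
8 | methyl 3,5-dihydroxy-4-methoxybenzoate | COC(=O)c1cc(O)c(OC)c(O)c1 | starting material
9 | methyl 3,5-bis(benzyloxy)-4-methoxybenzoate | COC(=O)c1cc(OCc2ccccc2)c(OC)c(OCc2ccccc2)c1 | intermediate
10 | [3,5-bis(benzyloxy)-4-methoxyphenyl]methanol | OCc1cc(OCc2ccccc2)c(OC)c(OCc2ccccc2)c1 | intermediate
11 | 3,5-bis(benzyloxy)-4-methoxybenzaldehyde | O=Cc1cc(OCc2ccccc2)c(OC)c(OCc2ccccc2)c1 | intermediate
12 | 1,3-bis(benzyloxy)-5-ethynyl-2-methoxybenzene | C#Cc1cc(OCc2ccccc2)c(OC)c(OCc2ccccc2)c1 | intermediate
13 | carbon monoxide | [C-]#[O+] | starting material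
14 | 1-(6-benzyloxy-2,4-dihydroxy-3-methoxyphenyl)-3-[3,5-bis(benzyloxy)-4-methoxyphenyl]prop-2-yn-1-one | COc1c(O)cc(OCc2ccccc2)c(C(=O)C#Cc2cc(OCc3ccccc3)c(OC)c(OCc3ccccc3)c2)c1O | intermediate
15 | (E)-1-(6-benzyloxy-2,4-dihydroxy-3-methoxyphenyl)-3-[3,5-bis(benzyloxy)-4-methoxyphenyl]-3-(diethylamino)prop-2-en-1-one | COc1c(O)cc(OCc2ccccc2)c(C(=O)/C=C(/N(CC)CC)c2cc(OCc3ccccc3)c(OC)c(OCc3ccccc3)c2)c1O | intermediate
16 | 5-benzyloxy-7-hydroxy-8-methoxy-2-[3,5-bis(benzyloxy)-4-methoxyphenyl]-4H-chromen-4-one | COc1c(O)cc(OCc2ccccc2)c2c(=O)cc(-c3cc(OCc4ccccc4)c(OC)c(OCc4ccccc4)c3)oc12 | intermediate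
17 | 5,7-bis(benzyloxy)-8-methoxy-2-[3,5-bis(benzyloxy)-4-methoxyphenyl]-4H-chromen-4-one | COc1c(OCc2ccccc2)cc(OCc2ccccc2)c2c(=O)cc(-c3cc(OCc4ccccc4)c(OC)c(OCc4ccccc4)c3)oc12 | intermediate
18 | 5,7-bis(benzyloxy)-3-lithio-8-methoxy-2-[3,5-bis(benzyloxy)-4-methoxyphenyl]-4H-chromen-4-one | COc1c(OCc2ccccc2)cc(OCc2ccccc2)c2c(=O)c([Li])c(-c3cc(OCc4ccccc4)c(OC)c(OCc4ccccc4)c3)oc12 | intermediate
19 | dimethyl {5,7-bis(benzyloxy)-8-methoxy-2-[3,5-bis(benzyloxy)-4-methoxyphenyl]-4-oxo-4H-chromen-3-yl}boronate | COc1c(OCc2ccccc2)cc(OCc2ccccc2)c2c(=O)c(B(OC)OC)c(-c3cc(OCc4ccccc4)c(OC)c(OCc4ccccc4)c3)oc12 | intermediate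
20 | 5,7-bis(benzyloxy)-3-hydroxy-8-methoxy-2-[3,5-bis(benzyloxy)-4-methoxyphenyl]-4H-chromen-4-one | COc1c(OCc2ccccc2)cc(OCc2ccccc2)c2c(=O)c(O)c(-c3cc(OCc4ccccc4)c(OC)c(OCc4ccccc4)c3)oc12 | intermediate
21 | 2-(3,5-dihydroxy-4-methoxyphenyl)-3,5,7-trihydroxy-8-methoxy-4H-chromen-4-one | COc1c(O)cc(-c2oc3c(OC)c(O)cc(O)c3c(=O)c2O)cc1O | target

**Step count**

Total step count: 14.
Longest linear sequence: 10 steps (steps 1–6, then 11–14). Steps 7–10 form the four-step ring B branch.

**Steps most likely to fail**

1. Step 11 (carbonylative annulation). Oxidative addition into the electron-rich C–I bond, which has substituents in both ortho positions, may be slow. Protodeiodination, capture of the aroylpalladium by Et2NH to give an amide, direct alkynylation with closure to a benzofuran, or 5-exo closure to an aurone could then take over. The fallback needs no palladium and no CO gas. It sets out from iodide 7 and alkyne 12 and rejoins the route at 14 and then 16. Iodide 7 is treated with MOMCl and iPr2NEt in CH2Cl2 to give 1-benzyloxy-2-iodo-4-methoxy-3,5-bis(methoxymethoxy)benzene F1. Iodine–magnesium exchange with iPrMgCl·LiCl in THF at −20 °C then gives [6-benzyloxy-3-methoxy-2,4-bis(methoxymethoxy)phenyl]magnesium chloride F2. In parallel, alkyne 12 is deprotonated with n-BuLi in THF at −78 °C to the lithium acetylide F3, which is acylated with N-methoxy-N-methylcarbamoyl chloride to give 3-[3,5-bis(benzyloxy)-4-methoxyphenyl]-N-methoxy-N-methylprop-2-ynamide F4. Addition of F2 to F4 (Weinreb ketone synthesis) should give, after aqueous NH4Cl, the bis-MOM ynone 1-[6-benzyloxy-3-methoxy-2,4-bis(methoxymethoxy)phenyl]-3-[3,5-bis(benzyloxy)-4-methoxyphenyl]prop-2-yn-1-one F5. HCl in MeOH at rt removes both MOM groups to give ynone 14, and Et2NH in EtOH closes it through enaminone 15 to chromone 16. The regiochemical argument is unchanged, because the benzyl ether still blocks the second ortho oxygen.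

2. Step 6 (mono-iodination). The free resorcinol may take up a second iodine at the equivalent C6 position or be oxidised by the iodinating agent, and the iodide may be lost again on acidic handling. The fallback lowers the ring reactivity before halogenation. It sets out from diol 6 and returns at iodide 7. Acetylation with Ac2O and pyridine gives 5-benzyloxy-2-methoxy-1,3-phenylene diacetate F6. Iodination of this less activated ring with NIS and catalytic CF3CO2H in MeCN should stop at 5-benzyloxy-4-iodo-2-methoxy-1,3-phenylene diacetate F7, since only the benzyloxy group activates strongly and the two open positions are again equivalent. Methanolysis with K2CO3 in degassed MeOH at 0 °C returns 7.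

3. Step 13 (C3 hydroxylation). The amide base may deprotonate a benzylic CH2 of the peri 5-benzyloxy group, leading to Wittig-type rearrangement, or add at C2 and open the pyranone. The hindered 3-lithio species may also be trapped incompletely by the borate. The fallback replaces deprotonation by oxygen transfer to the C2–C3 double bond. It sets out from flavone 17 and returns at flavonol 20. Dimethyldioxirane in acetone/CH2Cl2 at 0 °C should give the racemic, cis-fused 2,3-epoxide of 17, 5,7-bis(benzyloxy)-2,3-epoxy-8-methoxy-2-[3,5-bis(benzyloxy)-4-methoxyphenyl]chroman-4-one F8. Catalytic p-TsOH in CH2Cl2 then opens the epoxide at C2 (cation stabilised by O1 and the aryl group), and loss of the C3 proton gives 20.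

Further compounds
F1 | step 11 | 1-benzyloxy-2-iodo-4-methoxy-3,5-bis(methoxymethoxy)benzene | COc1c(OCOC)cc(OCc2ccccc2)c(I)c1OCOC
F2 | step 11 | [6-benzyloxy-3-methoxy-2,4-bis(methoxymethoxy)phenyl]magnesium chloride | COc1c(OCOC)cc(OCc2ccccc2)c([Mg]Cl)c1OCOC
F3 | step 11 | lithium [3,5-bis(benzyloxy)-4-methoxyphenyl]acetylide | [Li]C#Cc1cc(OCc2ccccc2)c(OC)c(OCc2ccccc2)c1
F4 | step 11 | 3-[3,5-bis(benzyloxy)-4-methoxyphenyl]-N-methoxy-N-methylprop-2-ynamide | CON(C)C(=O)C#Cc1cc(OCc2ccccc2)c(OC)c(OCc2ccccc2)c1
F5 | step 11 | 1-[6-benzyloxy-3-methoxy-2,4-bis(methoxymethoxy)phenyl]-3-[3,5-bis(benzyloxy)-4-methoxyphenyl]prop-2-yn-1-one | COc1c(OCOC)cc(OCc2ccccc2)c(C(=O)C#Cc2cc(OCc3ccccc3)c(OC)c(OCc3ccccc3)c2)c1OCOC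
F6 | step 6 | 5-benzyloxy-2-methoxy-1,3-phenylene diacetate | COc1c(OC(C)=O)cc(OCc2ccccc2)cc1OC(C)=O
F7 | step 6 | 5-benzyloxy-4-iodo-2-methoxy-1,3-phenylene diacetate | COc1c(OC(C)=O)cc(OCc2ccccc2)c(I)c1OC(C)=O
F8 | step 13 | 5,7-bis(benzyloxy)-2,3-epoxy-8-methoxy-2-[3,5-bis(benzyloxy)-4-methoxyphenyl]chroman-4-one (racemic, cis-fused, one enantiomer drawn) | O=C1[C@H]2O[C@@]2(c3cc(OCc4ccccc4)c(OC)c(OCc4ccccc4)c3)Oc3c(OC)c(OCc4ccccc4)cc(OCc4ccccc4)c31
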